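The route rests on cutting the C2–C3 bond of the dihydrofuran ring. C3 carries oxygen and C2 carries a three-carbon arm whose inner carbon can be a ketone, so O1–C2(acetyl)–C3(OH) is an aldol pair. The acetyl group supplies two carbons of the 1-formylvinyl arm and the third is added later. One amine-catalysed intramolecular aldol reaction forms C2–C3, closes the five-membered ring onto the benzene ring and sets both ring stereocentres (cis; C3 is inverted when it is esterified). Its precursor is an O-acetonyl salicylaldehyde that already bears the (R)-1-(tigloyloxy)ethyl group para to the ether oxygen.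

Key step: step 7

Remarks on the chemistry
- Configuration: the target is (2R,3S,1'R) with the C2 and C3 substituents trans. The aldol product with the same spatial arrangement at C2 is (2S,3R,1'R), because an acetyl group outranks C3 in the priority rules and the alkenyl groups do not.
- Assumption: the sense of induction of (S)-proline is taken from its hydroxyacetone aldol reactions ((E)-enamine, acid-directed delivery). Should experiment show the opposite sense, (R)-proline is used and nothing else changes.
- Design point 1: a phenol or phenoxide para to a benzylic ester expels the carboxylate through a quinone methide. The formyl group and the substituent on the phenol oxygen are therefore installed before the tiglate.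
- Design point 2: an O-acetonyl salicylaldehyde cyclises and dehydrates to a 2-acetylbenzofuran under alkylation base. The acetonyl group is therefore carried as a propargyl ether and set free without base.

Step 1
Reactants: 1 4'-hydroxyacetophenone; 2 paraformaldehyde
Product: 3 5-acetyl-2-hydroxybenzaldehyde
Conditions: MgCl2, Et3N, (CH2O)n, MeCN, reflux; 1 M HCl work-up
Reagents that add atoms: paraformaldehyde (2), C=O
Why: Casnati–Skattebøl ortho-formylation, in which magnesium holds the phenol oxygen and formaldehyde together so that the C–C bond forms only ortho to oxygen (both ortho positions are equivalent) and excess formaldehyde accepts the hydride that raises the new carbon to the aldehyde level.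

Step 2
Reactants: 3 5-acetyl-2-hydroxybenzaldehyde; 4 propargyl bromide
Product: 5 5-acetyl-2-(prop-2-yn-1-yloxy)benzaldehyde
Conditions: K2CO3, DMF, rt
Reagents that add atoms: propargyl bromide (4), C#CCBr
Why: Williamson ether synthesis on the acidic salicylaldehyde phenol, in which the propargyl group is a latent acetonyl group without acidic alpha-hydrogens, so the base-induced aldol–dehydration to a benzofuran (Rap–Stoermer reaction) cannot start.

Step 3
Reactants: 5 5-acetyl-2-(prop-2-yn-1-yloxy)benzaldehyde
Product: 6 1-[3-(dimethoxymethyl)-4-(prop-2-yn-1-yloxy)phenyl]ethan-1-one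
Conditions: HC(OMe)3, PPTS (cat.), MeOH, rt; Et3N quench
Reagents that add atoms: trimethyl orthoformate, COC(OC)OC; methanol (solvent, exchanges with it), CO
Why: Acid-catalysed acetalisation is much faster at the aldehyde than at the donor-substituted aryl methyl ketone, which leaves the ketone as the only reducible carbonyl group.

Step 4
Reactants: 6 1-[3-(dimethoxymethyl)-4-(prop-2-yn-1-yloxy)phenyl]ethan-1-one
Product: 7 (1R)-1-[3-(dimethoxymethyl)-4-(prop-2-yn-1-yloxy)phenyl]ethan-1-ol
Conditions: RuCl[(R,R)-TsDPEN](p-cymene) (1 mol%), HCO2Na, H2O/MeOH, 40 °C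
Reagents that add atoms: none
Why: Noyori asymmetric transfer hydrogenation, in which the (R,R)-TsDPEN ruthenium hydride delivers hydride and proton through its six-membered transition state to the face of aryl methyl ketones that gives the (R)-carbinol, while the near-neutral aqueous formate medium spares acetal and alkyne.

Step 5
Reactants: 7 (1R)-1-[3-(dimethoxymethyl)-4-(prop-2-yn-1-yloxy)phenyl]ethan-1-ol; 8 tiglic acid
Product: 9 (1R)-1-[3-(dimethoxymethyl)-4-(prop-2-yn-1-yloxy)phenyl]ethyl tiglate
Conditions: DCC, DMAP (cat.), CH2Cl2, 0 °C → rt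
Reagents that add atoms: tiglic acid (8), C/C=C(\C)C(=O)O
Why: Steglich esterification acylates at oxygen without breaking the C–O bond of the stereocentre, so the (R) configuration and the (E) geometry are kept, and with the phenol oxygen already alkylated no quinone methide can expel the new ester.

Step 6
Reactants: 9 (1R)-1-[3-(dimethoxymethyl)-4-(prop-2-yn-1-yloxy)phenyl]ethyl tiglate
Product: 11 2-(2-oxopropoxy)-5-[(1R)-1-(tigloyloxy)ethyl]benzaldehyde, via keto acetal 10 (not isolated)
Conditions: Ph3PAuNTf2 (2 mol%), MeOH/H2O, rt; then PPTS, acetone/H2O, rt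
Reagents that add atoms: water, O
Why: Gold-catalysed Markovnikov hydration of the terminal alkyne gives the methyl ketone without base, and mild aqueous acid then hydrolyses the very labile benzaldehyde dimethyl acetal, so the ketoaldehyde never meets a base and the benzylic ester sees only weak acid.

Step 7
Reactants: 11 2-(2-oxopropoxy)-5-[(1R)-1-(tigloyloxy)ethyl]benzaldehyde
Product: 13 (1R)-1-[(2S,3R)-2-acetyl-3-hydroxy-2,3-dihydrobenzofuran-5-yl]ethyl tiglate (acetyl and hydroxyl cis), via proline enamine 12 (not isolated)
Conditions: (S)-proline (30 mol%), DMF (dilute), 4 °C → rt; pH 7 buffer work-up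
Reagents that add atoms: none
Why: (S)-Proline condenses with the ketone to the (E)-enamine 12 on the oxygen-bearing methylene carbon, the enamine carbon C2 attacks the ortho aldehyde carbon C3 while the carboxylic acid hydrogen-bonds to and protonates the aldehyde oxygen, and water hydrolyses the iminium ion and returns the catalyst. The closest known reaction type is the proline-catalysed intramolecular aldol reaction of O-acetonyl ortho-acylphenols to 2-acyl-2,3-dihydrobenzofuran-3-ols, here with the more electrophilic aldehyde as acceptor. The dihydrofuran ring closes in the 5-enolexo, 5-exo-trig mode, with the enamine C=C and the aldehyde C=O both outside the new ring. C2 is set by the catalyst, whose acid group leads the aldehyde to one face of the anti (E)-enamine in the sense known from hydroxyacetone aldol reactions, which is (2S) here; C3 is set by the hydrogen bond, which in the nearly eclipsed five-ring transition state can only be kept if the aldehyde oxygen lies on the ring face that bears the enamine carbon chain, which gives the cis (3R) carbinol. The step needs reaction through the internal and not the methyl-side enamine and a single acceptor: the methyl side could only close a seven-membered ring, the aldehyde has no alpha-hydrogen, and the esters are inert. Near-neutral medium, low temperature and buffered work-up hold back loss of water to the benzofuran and epimerisation at C2, and any leak in facial control appears as a diastereomer because of the side-chain stereocentre and can be removed by chromatography.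

Step 8
Reactants: 13 (1R)-1-[(2S,3R)-2-acetyl-3-hydroxy-2,3-dihydrobenzofuran-5-yl]ethyl tiglate
Product: 14 (1R)-1-[(2S,3R)-2-acetyl-3-(tert-butyldimethylsilyloxy)-2,3-dihydrobenzofuran-5-yl]ethyl tiglate
Conditions: TBSOTf, 2,6-lutidine, CH2Cl2, −78 °C
Reagents that add atoms: tert-butyldimethylsilyl triflate, CC(C)(C)[Si](C)(C)OS(=O)(=O)C(F)(F)F
Why: Silyl ether formation with a silyl triflate and a hindered pyridine base at low temperature is too weakly basic to epimerise C2 or to start E1cB loss of water, and it blocks retro-aldol cleavage and elimination in the next step.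

Step 9
Reactants: 14 (1R)-1-[(2S,3R)-2-acetyl-3-(tert-butyldimethylsilyloxy)-2,3-dihydrobenzofuran-5-yl]ethyl tiglate; 15 dibromomethane
Product: 16 (1R)-1-[(2R,3R)-3-(tert-butyldimethylsilyloxy)-2-(prop-1-en-2-yl)-2,3-dihydrobenzofuran-5-yl]ethyl tiglate (cis)
Conditions: Zn, CH2Br2, TiCl4, THF (reagent aged at 5 °C); then 14 in CH2Cl2, 0 °C → rt
Reagents that add atoms: dibromomethane (15), BrCBr
Why: Lombardo methylenation uses a non-basic, THF-tempered methylene dimetal reagent that turns enolisable ketones into 1,1-disubstituted alkenes without epimerisation at C2 and leaves esters alone, and it adds the third carbon of the side arm.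

Step 10
Reactants: 16 (1R)-1-[(2R,3R)-3-(tert-butyldimethylsilyloxy)-2-(prop-1-en-2-yl)-2,3-dihydrobenzofuran-5-yl]ethyl tiglate
Product: 17 (1R)-1-[(2R,3R)-3-hydroxy-2-(prop-1-en-2-yl)-2,3-dihydrobenzofuran-5-yl]ethyl tiglate (cis)
Conditions: TBAF, AcOH, THF, 0 °C → rt
Reagents that add atoms: none
Why: Fluoride-induced desilylation buffered with acetic acid frees the C3 carbinol without ester cleavage, and C2 is no longer acidic once the ketone is gone.

Step 11
Reactants: 17 (1R)-1-[(2R,3R)-3-hydroxy-2-(prop-1-en-2-yl)-2,3-dihydrobenzofuran-5-yl]ethyl tiglate; 8 tiglic acid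
Product: 18 (2R,3S)-2-(prop-1-en-2-yl)-5-[(1R)-1-(tigloyloxy)ethyl]-2,3-dihydrobenzofuran-3-yl tiglate (trans)
Conditions: PPh3, DIAD, toluene, −20 °C → rt
Reagents that add atoms: tiglic acid (8), C/C=C(\C)C(=O)O
Why: Mitsunobu esterification, in which the C3 hydroxyl is activated on phosphorus and displaced by tiglate in an SN2 process from the face anti to the leaving group, which is also the face remote from the cis isopropenyl group, so that C3 is inverted from (R) to (S) and the trans diester results, an ion-pair pathway being steered to the same face.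

Step 12
Reactants: 18 (2R,3S)-2-(prop-1-en-2-yl)-5-[(1R)-1-(tigloyloxy)ethyl]-2,3-dihydrobenzofuran-3-yl tiglate
Product: 19 (2R,3S)-2-(3-hydroxyprop-1-en-2-yl)-5-[(1R)-1-(tigloyloxy)ethyl]-2,3-dihydrobenzofuran-3-yl tiglate
Conditions: SeO2 (cat.), t-BuOOH, CH2Cl2, 0 °C → rt
Reagents that add atoms: tert-butyl hydroperoxide, CC(C)(C)OO; selenium dioxide (oxygen carrier), O=[Se]=O
Why: Selenium dioxide allylic oxidation (ene reaction followed by a [2,3]-sigmatropic shift) attacks the most electron-rich alkene, the 1,1-disubstituted isopropenyl group, at its methyl group, whereas the conjugated tiglate alkenes react much more slowly at this temperature.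

Step 13
Reactants: 19 (2R,3S)-2-(3-hydroxyprop-1-en-2-yl)-5-[(1R)-1-(tigloyloxy)ethyl]-2,3-dihydrobenzofuran-3-yl tiglate
Product: 20 (2R,3S)-2-(3-oxoprop-1-en-2-yl)-5-[(1R)-1-(tigloyloxy)ethyl]-2,3-dihydrobenzofuran-3-yl tiglate (target)
Conditions: MnO2 (activated), CH2Cl2, rt
Reagents that add atoms: none
Why: Allylic alcohol oxidation with activated MnO2 is neutral, heterogeneous and selective, brings the alcohol and any enal already formed in step 12 to the same product, and touches no stereocentre.

Compound list
1 | 4'-hydroxyacetophenone | CC(=O)c1ccc(O)cc1 | starting material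
2 | paraformaldehyde (written as formaldehyde) | C=O | starting material
3 | 5-acetyl-2-hydroxybenzaldehyde | CC(=O)c1ccc(O)c(C=O)c1 | intermediate
4 | propargyl bromide | C#CCBr | starting material
5 | 5-acetyl-2-(prop-2-yn-1-yloxy)benzaldehyde | CC(=O)c1ccc(OCC#C)c(C=O)c1 | intermediate
6 | 1-[3-(dimethoxymethyl)-4-(prop-2-yn-1-yloxy)phenyl]ethan-1-one | CC(=O)c1ccc(OCC#C)c(C(OC)OC)c1 | intermediate
7 | (1R)-1-[3-(dimethoxymethyl)-4-(prop-2-yn-1-yloxy)phenyl]ethan-1-ol | C#CCOc1ccc([C@@H](C)O)cc1C(OC)OC | intermediate
8 | tiglic acid, (E)-2-methylbut-2-enoic acid | C/C=C(\C)C(=O)O | starting material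
9 | (1R)-1-[3-(dimethoxymethyl)-4-(prop-2-yn-1-yloxy)phenyl]ethyl tiglate | C#CCOc1ccc([C@@H](C)OC(=O)/C(C)=C/C)cc1C(OC)OC | intermediate
10 | (1R)-1-[3-(dimethoxymethyl)-4-(2-oxopropoxy)phenyl]ethyl tiglate (keto acetal, not isolated) | CC(=O)COc1ccc([C@@H](C)OC(=O)/C(C)=C/C)cc1C(OC)OC | intermediate
11 | 2-(2-oxopropoxy)-5-[(1R)-1-(tigloyloxy)ethyl]benzaldehyde | CC(=O)COc1ccc([C@@H](C)OC(=O)/C(C)=C/C)cc1C=O | intermediate
12 | (E)-enamine from the ketone of 11 and (S)-proline (not isolated) | C/C(N1CCC[C@H]1C(=O)O)=C\Oc1ccc([C@@H](C)OC(=O)/C(C)=C/C)cc1C=O | intermediate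
13 | (1R)-1-[(2S,3R)-2-acetyl-3-hydroxy-2,3-dihydrobenzofuran-5-yl]ethyl tiglate, cis | CC(=O)[C@H]1Oc2ccc([C@@H](C)OC(=O)/C(C)=C/C)cc2[C@H]1O | intermediate
14 | (1R)-1-[(2S,3R)-2-acetyl-3-(tert-butyldimethylsilyloxy)-2,3-dihydrobenzofuran-5-yl]ethyl tiglate, cis | CC(=O)[C@H]1Oc2ccc([C@@H](C)OC(=O)/C(C)=C/C)cc2[C@H]1O[Si](C)(C)C(C)(C)C | intermediate
15 | dibromomethane | BrCBr | starting material
16 | (1R)-1-[(2R,3R)-3-(tert-butyldimethylsilyloxy)-2-(prop-1-en-2-yl)-2,3-dihydrobenzofuran-5-yl]ethyl tiglate, cis | C=C(C)[C@H]1Oc2ccc([C@@H](C)OC(=O)/C(C)=C/C)cc2[C@H]1O[Si](C)(C)C(C)(C)C | intermediate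
17 | (1R)-1-[(2R,3R)-3-hydroxy-2-(prop-1-en-2-yl)-2,3-dihydrobenzofuran-5-yl]ethyl tiglate, cis | C=C(C)[C@H]1Oc2ccc([C@@H](C)OC(=O)/C(C)=C/C)cc2[C@H]1O | intermediate
18 | (2R,3S)-2-(prop-1-en-2-yl)-5-[(1R)-1-(tigloyloxy)ethyl]-2,3-dihydrobenzofuran-3-yl tiglate, trans | C=C(C)[C@H]1Oc2ccc([C@@H](C)OC(=O)/C(C)=C/C)cc2[C@@H]1OC(=O)/C(C)=C/C | intermediate
19 | (2R,3S)-2-(3-hydroxyprop-1-en-2-yl)-5-[(1R)-1-(tigloyloxy)ethyl]-2,3-dihydrobenzofuran-3-yl tiglate | C=C(CO)[C@H]1Oc2ccc([C@@H](C)OC(=O)/C(C)=C/C)cc2[C@@H]1OC(=O)/C(C)=C/C | intermediate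
20 | (2R,3S)-2-(3-oxoprop-1-en-2-yl)-5-[(1R)-1-(tigloyloxy)ethyl]-2,3-dihydrobenzofuran-3-yl tiglate | C=C(C=O)[C@H]1Oc2ccc([C@@H](C)OC(=O)/C(C)=C/C)cc2[C@@H]1OC(=O)/C(C)=C/C | target

Total step count: 13. Longest linear sequence: 13, all steps linear from 1 (12 where 3 is bought instead of made).

Steps most likely to fail

1. Step 7. The aldol may lose water while still bound to the amine, driven by aromatisation to the benzofuran. C2 may epimerise, and facial control may be incomplete. The fallback sets out from 11 and comes back at 14. It replaces enamine activation by a silicon-mediated Mukaiyama-type closure of the same bond.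
   - 11 is treated with TBSOTf and Et3N in CH2Cl2 at −78 °C, which should give the (Z)-silyl enol ether F1 on the oxygen-bearing carbon.
   - The silyl triflate still present activates the aldehyde. The enol ether closes C2–C3 and the silyl group passes to the C3 oxygen, so a free beta-hydroxy ketone never exists and the separate silylation is saved.
   - Catalyst control is given up. 14 would be accompanied by the (2R,3S)-cis silyl ether F2, the (2S,3S)-trans silyl ether F3 and the (2R,3R)-trans silyl ether F4.
   - The side-chain stereocentre makes all four compounds diastereomers, so 14 is separated by chromatography.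

2. Step 11. The activated C3 oxygen may leave together with the anti C2–H to give the aromatic 2-isopropenylbenzofuran. Displacement may also be slow because tiglic acid is a weak acid. The fallback sets out from 17 and comes back at 18. It separates the inversion from the tigloylation.
   - A Mitsunobu reaction with the more acidic chloroacetic acid (PPh3, DIAD, toluene) has a less basic carboxylate and faster capture, and should give the trans chloroacetate F5.
   - Brief methanolysis (K2CO3 cat., MeOH, 0 °C) removes the far more labile chloroacetyl group in the presence of the tiglate and gives the trans alcohol F6.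
   - Steglich esterification of F6 with 8 (DCC, DMAP) proceeds with retention and gives 18.

3. Step 12. Oxidation may also occur at the tiglate methyl groups or at C2–H, may run on past the alcohol in an uncontrolled way, or may stall. The fallback sets out from 18 and comes back at 20, passing by 19. It replaces the selenium C–H oxidation by an electrophilic ene-type chlorination.
   - Hypochlorous acid made from Ca(OCl)2 and CO2 in CH2Cl2/H2O at 0 °C selects the electron-rich isopropenyl alkene over the conjugated esters. With shift of the double bond it gives the allylic chloride F7.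
   - Oxidation of this activated halide with N-methylmorpholine N-oxide in MeCN (displacement at oxygen, then loss of the amine) gives the enal 20 directly.

Further compounds
F1 | step 7 | (Z)-tert-butyldimethylsilyl enol ether of 11 on the oxygen-bearing carbon | C/C(O[Si](C)(C)C(C)(C)C)=C/Oc1ccc([C@@H](C)OC(=O)/C(C)=C/C)cc1C=O
F2 | step 7 | (1R)-1-[(2R,3S)-2-acetyl-3-(tert-butyldimethylsilyloxy)-2,3-dihydrobenzofuran-5-yl]ethyl tiglate, cis | CC(=O)[C@@H]1Oc2ccc([C@@H](C)OC(=O)/C(C)=C/C)cc2[C@@H]1O[Si](C)(C)C(C)(C)C
F3 | step 7 | (1R)-1-[(2S,3S)-2-acetyl-3-(tert-butyldimethylsilyloxy)-2,3-dihydrobenzofuran-5-yl]ethyl tiglate, trans | CC(=O)[C@H]1Oc2ccc([C@@H](C)OC(=O)/C(C)=C/C)cc2[C@@H]1O[Si](C)(C)C(C)(C)C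
F4 | step 7 | (1R)-1-[(2R,3R)-2-acetyl-3-(tert-butyldimethylsilyloxy)-2,3-dihydrobenzofuran-5-yl]ethyl tiglate, trans | CC(=O)[C@@H]1Oc2ccc([C@@H](C)OC(=O)/C(C)=C/C)cc2[C@H]1O[Si](C)(C)C(C)(C)C
F5 | step 11 | (1R)-1-[(2R,3S)-3-(chloroacetoxy)-2-(prop-1-en-2-yl)-2,3-dihydrobenzofuran-5-yl]ethyl tiglate, trans | C=C(C)[C@H]1Oc2ccc([C@@H](C)OC(=O)/C(C)=C/C)cc2[C@@H]1OC(=O)CCl
F6 | step 11 | (1R)-1-[(2R,3S)-3-hydroxy-2-(prop-1-en-2-yl)-2,3-dihydrobenzofuran-5-yl]ethyl tiglate, trans | C=C(C)[C@H]1Oc2ccc([C@@H](C)OC(=O)/C(C)=C/C)cc2[C@@H]1O
F7 | step 12 | (2R,3S)-2-(3-chloroprop-1-en-2-yl)-5-[(1R)-1-(tigloyloxy)ethyl]-2,3-dihydrobenzofuran-3-yl tiglate | C=C(CCl)[C@H]1Oc2ccc([C@@H](C)OC(=O)/C(C)=C/C)cc2[C@@H]1OC(=O)/C(C)=C/C
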